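**Retrosynthetic overview**

- Labels: C1 (bears ArA = 3-hydroxy-4,5-dimethoxyphenyl), O2, C3, C3a, C4 (bears ArB = 3,4,5-trimethoxyphenyl), O5, C6, C6a. Ring 1 = C1–O2–C3–C3a–C6a and ring 2 = C3a–C4–O5–C6–C6a. Both aryl groups are exo and the fusion is cis.
- Feature exploited: CH2 C6 sits on bridgehead C6a next to bridgehead C3a, so a C3a–C6 bond turns C6/C6a/C3a into a cyclopropane fused to ring 1 written as a lactone (C3 = carbonyl, extra ester on C3a). Breaking that strained bond at C6 frees an electrophile at C6 and a nucleophile at C3a, which is what ring 2 needs.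
- Late disconnections: phenol to its benzyl ether; the O2–C3 ether of ring 1 to the C1/C3 diol and on to the C3 lactone; H on C3a to the angular methyl ester.
- Key disconnection: C3a–C4 and O5–C6 of ring 2, giving 3,4,5-trimethoxybenzaldehyde and the cyclopropane lactone (formal 3+2 relayed by iodide).
- The cyclopropane lactone goes back to the diazomalonate of a resolved (S)-1-arylallyl alcohol. Ring order: ring 1 (as lactone) together with the cyclopropane, then ring 2, then ring 1 again as the ether.

Key step: step 7

Remark: the atom labels C1–C6a of the target bicycle are kept for the corresponding atoms in every intermediate.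

Step 1
Reactants: 1 3-hydroxy-4,5-dimethoxybenzaldehyde; 2 benzyl bromide
Product: 3 3-(benzyloxy)-4,5-dimethoxybenzaldehyde
Conditions: K2CO3, DMF, 25 °C
Reagents that add atoms: benzyl bromide 2, BrCc1ccccc1
Why: Williamson ether synthesis on the only acidic OH, with the aldehyde inert to K2CO3 and the benzyl ether able to withstand every step up to the final hydrogenolysis.

Step 2
Reactants: 3 3-(benzyloxy)-4,5-dimethoxybenzaldehyde; 4 vinylmagnesium bromide
Product: 5 rac-1-[3-(benzyloxy)-4,5-dimethoxyphenyl]prop-2-en-1-ol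
Conditions: THF, −78 to 0 °C; aqueous work-up
Reagents that add atoms: vinylmagnesium bromide 4, C=C[Mg]Br
Why: Grignard 1,2-addition to a non-enolisable aryl aldehyde, which creates C1 as a racemate to be resolved in the next step.

Step 3
Reactants: 5 rac-1-[3-(benzyloxy)-4,5-dimethoxyphenyl]prop-2-en-1-ol
Product: 6 (S)-1-[3-(benzyloxy)-4,5-dimethoxyphenyl]prop-2-en-1-ol
Conditions: Ti(OiPr)4 (cat.), L-(+)-DIPT (cat.), t-BuOOH (0.6 equiv), 4 Å MS, CH2Cl2, −20 °C
Reagents that add atoms: none
Why: Sharpless kinetic resolution, in which the titanium L-(+)-tartrate complex epoxidises the (R)-carbinol much faster, so stopping slightly beyond half conversion should leave the (S)-alcohol with the C1 configuration of the target, the polar epoxy alcohol being removed by chromatography.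

Step 4
Reactants: 6 (S)-1-[3-(benzyloxy)-4,5-dimethoxyphenyl]prop-2-en-1-ol; 7 methyl malonyl chloride
Product: 8 (S)-1-[3-(benzyloxy)-4,5-dimethoxyphenyl]allyl methyl malonate
Conditions: pyridine, CH2Cl2, 0 °C
Reagents that add atoms: methyl malonyl chloride 7, COC(=O)CC(=O)Cl
Why: O-acylation of the alcohol by an acid chloride, in which the C1–O bond is not broken and the configuration is therefore kept.

Step 5
Reactants: 8 (S)-1-[3-(benzyloxy)-4,5-dimethoxyphenyl]allyl methyl malonate; 9 4-acetamidobenzenesulfonyl azide
Product: 10 (S)-1-[3-(benzyloxy)-4,5-dimethoxyphenyl]allyl methyl 2-diazomalonate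
Conditions: Et3N, MeCN, 0 to 25 °C
Reagents that add atoms: 4-acetamidobenzenesulfonyl azide 9, CC(=O)Nc1ccc(cc1)S(=O)(=O)N=[N+]=[N-]
Why: Regitz diazo transfer to the doubly activated malonate CH2 under a mild amine base that leaves the allylic benzylic ester untouched.

Step 6
Reactants: 10 (S)-1-[3-(benzyloxy)-4,5-dimethoxyphenyl]allyl methyl 2-diazomalonate
Product: 11 methyl (1R,4S,5S)-4-[3-(benzyloxy)-4,5-dimethoxyphenyl]-2-oxo-3-oxabicyclo[3.1.0]hexane-1-carboxylate (aryl trans to the cyclopropane CH2)
Conditions: Rh2(OAc)4 (1 mol %), 1,2-dichloroethane, 80 °C, slow addition of 10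
Reagents that add atoms: none
Why: Rhodium-carbenoid intramolecular cyclopropanation of the terminal vinyl group, a standard reaction of allyl diazomalonates, forms lactone ring 1 and the C3a–C6–C6a cyclopropane at once; the fusion can only be cis, and the transition state with C1–H turned towards the alkene and ArA pseudo-equatorial avoids allylic strain, so C6a and C3a should follow from C1 with ArA trans to C6.

Step 7
Reactants: 11 methyl (1R,4S,5S)-4-[3-(benzyloxy)-4,5-dimethoxyphenyl]-2-oxo-3-oxabicyclo[3.1.0]hexane-1-carboxylate; 12 3,4,5-trimethoxybenzaldehyde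
Product: 15 O-benzyl furofuranone ester (1S,3aS,4R,6aR; carbonyl at C3; CO2Me on C3a; both aryl groups exo), via iodomethyl magnesium enolate 13 (not isolated), via magnesium aldolate 14 (not isolated)
Conditions: MgI2 (1.0 equiv, anhydrous), 12 (2 equiv), THF, 60 °C, sealed tube
Reagents that add atoms: 3,4,5-trimethoxybenzaldehyde 12, COc1cc(C=O)cc(OC)c1OC; magnesium iodide, [Mg+2].[I-].[I-] (its atoms are held only in 13 and 14 and are returned on ring closure)
Why: Proposed new method: MgI2 chelates the lactone and ester carbonyls on C3a and iodide attacks CH2 C6 from the rear in an SN2 homo-conjugate opening that breaks the strained C3a–C6 bond and gives the iodomethyl enolate 13; 13 adds reversibly to aldehyde 12 (C3a–C4), and the alkoxide of aldolate 14 displaces the iodide (O5–C6), which returns MgI2. The closest known reaction type is the MgI2-mediated ring expansion of carbonyl-activated cyclopropanes (spirocyclopropyl oxindoles, methylenecyclopropane amides) with imines or aldehydes, together with the Lewis acid–iodide halo-aldol of cyclopropyl ketones, but a cyclopropane activated by a lactone and an ester has not been tried. Ring 2, the only ring formed, closes 5-exo-tet. C3a is controlled by C6a: only the aldolate that carries C4 on the same face as the CH2I group can reach C6, the aldolate of the other face reverts, and the product is therefore cis-fused. C4 is controlled in the same ring closure under Curtin–Hammett conditions, since an endo ArB would be pushed against the rigid C3=O/O2 edge inside the fold whereas an exo ArB meets only the ester, which can turn its flat face towards it; this bias is smaller than in a bicycle with bridgehead H and is the main uncertainty. The step needs opening at C6 rather than at C6a or at benzylic C1, which is secured by the primary, unhindered nature of C6 and by the C3a–C6 bond lying out of the lactone plane, where it overlaps with the C3=O π* orbital, while C3a–C6a lies in that plane.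

Step 8
Reactants: 15 O-benzyl furofuranone ester
Product: 16 (1S,3aS,4S,6aR)-1-[3-(benzyloxy)-4,5-dimethoxyphenyl]-4-(3,4,5-trimethoxyphenyl)tetrahydro-1H,3H-furo[3,4-c]furan-3-one
Conditions: LiCl, H2O, DMSO, 140 °C
Reagents that add atoms: none
Why: Krapcho dealkoxycarbonylation, in which chloride removes the ester methyl group by SN2, the carboxylate alpha to the lactone carbonyl loses CO2, and the lactone enolate is protonated to the only accessible cis-fused bicycle, so H3a ends on the convex face beside H6a while C1, C4 and C6a are untouched.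

Step 9
Reactants: 16 furofuranone
Product: 17 (S)-[3-(benzyloxy)-4,5-dimethoxyphenyl][(3R,4R,5S)-4-(hydroxymethyl)-5-(3,4,5-trimethoxyphenyl)tetrahydrofuran-3-yl]methanol
Conditions: LiAlH4, THF, 0 °C; aqueous work-up
Reagents that add atoms: none
Why: Hydride reduction of a lactone to the 1,4-diol, with aryl, benzyl and cyclic ethers inert and no stereocentre involved.

Step 10
Reactants: 17 diol; 18 methanesulfonyl chloride
Product: 19 primary mesylate of 17 (C3–OMs, C1–OH free)
Conditions: MsCl (1.05 equiv), Et3N, CH2Cl2, −30 °C; cold work-up, used crude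
Reagents that add atoms: methanesulfonyl chloride 18, CS(=O)(=O)Cl
Why: Selective sulfonylation of the unhindered primary alcohol at low temperature with one equivalent of reagent, the secondary benzylic alcohol at C1 reacting much more slowly.

Step 11
Reactants: 19 primary mesylate
Product: 20 (1S,3aR,4S,6aR)-1-[3-(benzyloxy)-4,5-dimethoxyphenyl]-4-(3,4,5-trimethoxyphenyl)tetrahydro-1H,3H-furo[3,4-c]furan
Conditions: NaH, THF, 0 to 25 °C
Reagents that add atoms: none
Why: Intramolecular Williamson etherification (5-exo-tet) in which the C1 alkoxide displaces the primary mesylate at C3, so the C1–O bond is retained, ArA stays exo and ring 1 is re-formed cis-fused.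

Step 12
Reactants: 20 O-benzyl furofuran
Product: 21 5-[(1S,3aR,4S,6aR)-4-(3,4,5-trimethoxyphenyl)tetrahydro-1H,3H-furo[3,4-c]furan-1-yl]-2,3-dimethoxyphenol (target)
Conditions: H2 (1 atm), 10 % Pd/C, EtOAc, 25 °C, stopped after uptake of one equivalent
Reagents that add atoms: none
Why: Catalytic hydrogenolysis of the aryl benzyl ether, which should be cleaved faster than the two hindered secondary benzylic C–O bonds of the bicycle in a neutral solvent.

**Compound list**

1 | 3-hydroxy-4,5-dimethoxybenzaldehyde | COc1cc(C=O)cc(O)c1OC | starting material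
2 | benzyl bromide | BrCc1ccccc1 | starting material
3 | 3-(benzyloxy)-4,5-dimethoxybenzaldehyde | COc1cc(C=O)cc(OCc2ccccc2)c1OC | intermediate
4 | vinylmagnesium bromide | C=C[Mg]Br | starting material
5 | rac-1-[3-(benzyloxy)-4,5-dimethoxyphenyl]prop-2-en-1-ol | COc1cc(C(O)C=C)cc(OCc2ccccc2)c1OC | intermediate
6 | (S)-1-[3-(benzyloxy)-4,5-dimethoxyphenyl]prop-2-en-1-ol | COc1cc([C@@H](O)C=C)cc(OCc2ccccc2)c1OC | intermediate
7 | methyl malonyl chloride (methyl 3-chloro-3-oxopropanoate) | COC(=O)CC(=O)Cl | starting material
8 | (S)-1-[3-(benzyloxy)-4,5-dimethoxyphenyl]allyl methyl malonate | COc1cc([C@@H](OC(=O)CC(=O)OC)C=C)cc(OCc2ccccc2)c1OC | intermediate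
9 | 4-acetamidobenzenesulfonyl azide | CC(=O)Nc1ccc(cc1)S(=O)(=O)N=[N+]=[N-] | starting material
10 | (S)-1-[3-(benzyloxy)-4,5-dimethoxyphenyl]allyl methyl 2-diazomalonate | COc1cc([C@@H](OC(=O)C(=[N+]=[N-])C(=O)OC)C=C)cc(OCc2ccccc2)c1OC | intermediate
11 | methyl (1R,4S,5S)-4-[3-(benzyloxy)-4,5-dimethoxyphenyl]-2-oxo-3-oxabicyclo[3.1.0]hexane-1-carboxylate, aryl trans to the cyclopropane CH2 | COc1cc([C@H]2OC(=O)[C@]3(C(=O)OC)C[C@H]23)cc(OCc2ccccc2)c1OC | intermediate
12 | 3,4,5-trimethoxybenzaldehyde | COc1cc(C=O)cc(OC)c1OC | starting material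
13 | iodomagnesium enolate of the ring 1 lactone ester, CH2I on C6a trans to ArA on C1 (not isolated) | COc1cc([C@H]2OC(O[Mg]I)=C(C(=O)OC)[C@@H]2CI)cc(OCc2ccccc2)c1OC | intermediate
14 | iodomagnesium aldolate, C4 arm on C3a cis to CH2I on C6a (not isolated) | COc1cc([C@H]2OC(=O)[C@](C(=O)OC)([C@H](O[Mg]I)c3cc(OC)c(OC)c(OC)c3)[C@@H]2CI)cc(OCc2ccccc2)c1OC | intermediate
15 | methyl (1S,3aS,4R,6aR)-1-[3-(benzyloxy)-4,5-dimethoxyphenyl]-3-oxo-4-(3,4,5-trimethoxyphenyl)tetrahydro-1H,3H-furo[3,4-c]furan-3a(4H)-carboxylate | COc1cc([C@H]2OC(=O)[C@@]3(C(=O)OC)[C@@H]2CO[C@@H]3c2cc(OC)c(OC)c(OC)c2)cc(OCc2ccccc2)c1OC | intermediate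
16 | (1S,3aS,4S,6aR)-1-[3-(benzyloxy)-4,5-dimethoxyphenyl]-4-(3,4,5-trimethoxyphenyl)tetrahydro-1H,3H-furo[3,4-c]furan-3-one | COc1cc([C@H]2OC(=O)[C@H]3[C@@H]2CO[C@@H]3c2cc(OC)c(OC)c(OC)c2)cc(OCc2ccccc2)c1OC | intermediate
17 | (S)-[3-(benzyloxy)-4,5-dimethoxyphenyl][(3R,4R,5S)-4-(hydroxymethyl)-5-(3,4,5-trimethoxyphenyl)tetrahydrofuran-3-yl]methanol | COc1cc([C@@H](O)[C@H]2CO[C@H](c3cc(OC)c(OC)c(OC)c3)[C@H]2CO)cc(OCc2ccccc2)c1OC | intermediate
18 | methanesulfonyl chloride | CS(=O)(=O)Cl | starting material
19 | primary methanesulfonate of 17 (C3–OMs, C1–OH free) | COc1cc([C@@H](O)[C@H]2CO[C@H](c3cc(OC)c(OC)c(OC)c3)[C@H]2COS(C)(=O)=O)cc(OCc2ccccc2)c1OC | intermediate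
20 | (1S,3aR,4S,6aR)-1-[3-(benzyloxy)-4,5-dimethoxyphenyl]-4-(3,4,5-trimethoxyphenyl)tetrahydro-1H,3H-furo[3,4-c]furan | COc1cc([C@H]2OC[C@H]3[C@@H]2CO[C@@H]3c2cc(OC)c(OC)c(OC)c2)cc(OCc2ccccc2)c1OC | intermediate
21 | 5-[(1S,3aR,4S,6aR)-4-(3,4,5-trimethoxyphenyl)tetrahydro-1H,3H-furo[3,4-c]furan-1-yl]-2,3-dimethoxyphenol | COc1cc([C@H]2OC[C@H]3[C@@H]2CO[C@@H]3c2cc(OC)c(OC)c(OC)c2)cc(O)c1OC | target

**Step count**

Total step count: 12. Longest linear sequence: 12 steps (from 1).

**Steps most likely to fail**

1. Step 7 (Proposed new method).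
   - What may go wrong: re-closure of enolate 13 to the cyclopropane may outrun its capture by the aldehyde. Heating with iodide may start loss of the ester methyl group or ionisation at benzylic C1. The exo/endo discrimination at C4 may be poor because the angular ester shares the convex face with ArB.
   - Fallback: known chemistry with O5–C6 made first, setting out from 11 and coming back at 16. Sc(OTf)3-catalysed homo-conjugate addition of 3,4,5-trimethoxybenzyl alcohol to C6 of 11 should give the trimethoxybenzyl ether lactone ester F1. Krapcho dealkoxycarbonylation then gives the ether lactone F2. LiHMDS and 2,2,2-trifluoroethyl trifluoroacetate give the α-trifluoroacetyl lactone F3, and detrifluoroacetylative diazo transfer with methanesulfonyl azide and Et3N gives the α-diazo lactone F4. Rh2(OAc)4-catalysed 1,5 C–H insertion of the carbenoid into the benzylic OCH2 group forms C3a–C4 within the tether, which enforces the cis fusion, and is expected to give the endo-ArB furofuranone F5. Acid equilibration at C4 through the benzylic cation (catalytic camphorsulfonic acid, 1,2-dichloroethane) is the reaction type known from the epimerisation of furofuran lignans. It leads to 16, and unconverted endo isomer is recycled. The same equilibration would serve material in which step 7 had closed with ArB endo.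

2. Step 6.
   - What may go wrong: the carbenoid may be diverted to cycloaddition on the electron-rich ring ArA or to insertion into the activated C1–H bond, and the facial selectivity that places ArA trans to C6 may be modest.
   - Fallback: a radical-polar sequence without a diazo compound, setting out from 8 and coming back at 11. Iodination of the sodium enolate of 8 with N-iodosuccinimide gives the iodomalonate F6. Iodine atom-transfer 5-exo radical cyclisation ((Bu3Sn)2, sun lamp, benzene, 80 °C) should give the iodomethyl lactone ester F7, with CH2I trans to ArA as is usual for such cyclisations. DBU then closes the cyclopropane 3-exo-tet to 11. F7 is also the conjugate acid of enolate 13.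

3. Step 8.
   - What may go wrong: at the temperature needed to dealkylate the hindered angular ester, chloride attack or ionisation at benzylic C1 and beta-elimination and re-addition of O5 at the enolate stage could erode C1 and C4.
   - Fallback: acyl–oxygen cleavage followed by a separate, milder decarboxylation, setting out from 15 and coming back at 16. LiOH in aqueous THF/MeOH saponifies the ester and opens the lactone to the hydroxy malonic diacid F8, with the C1–O bond intact. Acidification re-closes ring 1 to the lactone carboxylic acid F9, and warming in toluene decarboxylates this malonic half-acid to 16 with protonation to the cis-fused bicycle.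

**Further compounds**

F1 | step 7 | methyl 5-[3-(benzyloxy)-4,5-dimethoxyphenyl]-2-oxo-4-[(3,4,5-trimethoxybenzyloxy)methyl]tetrahydrofuran-3-carboxylate, all neighbours trans, C3a epimerisable | COc1cc([C@H]2OC(=O)[C@@H](C(=O)OC)[C@@H]2COCc2cc(OC)c(OC)c(OC)c2)cc(OCc2ccccc2)c1OC
F2 | step 7 | 5-[3-(benzyloxy)-4,5-dimethoxyphenyl]-4-[(3,4,5-trimethoxybenzyloxy)methyl]dihydrofuran-2(3H)-one, trans | COc1cc([C@H]2OC(=O)C[C@@H]2COCc2cc(OC)c(OC)c(OC)c2)cc(OCc2ccccc2)c1OC
F3 | step 7 | α-trifluoroacetyl derivative of F2 (C3a epimers and enol) | COc1cc([C@H]2OC(=O)C(C(=O)C(F)(F)F)[C@@H]2COCc2cc(OC)c(OC)c(OC)c2)cc(OCc2ccccc2)c1OC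
F4 | step 7 | α-diazo derivative of F2 | COc1cc([C@H]2OC(=O)C(=[N+]=[N-])[C@@H]2COCc2cc(OC)c(OC)c(OC)c2)cc(OCc2ccccc2)c1OC
F5 | step 7 | C4 epimer of 16 (ArB endo, ArA exo) | COc1cc([C@H]2OC(=O)[C@H]3[C@@H]2CO[C@H]3c2cc(OC)c(OC)c(OC)c2)cc(OCc2ccccc2)c1OC
F6 | step 6 | (S)-1-[3-(benzyloxy)-4,5-dimethoxyphenyl]allyl methyl 2-iodomalonate (epimers at C–I) | COc1cc([C@@H](OC(=O)C(I)C(=O)OC)C=C)cc(OCc2ccccc2)c1OC
F7 | step 6 | methyl 5-[3-(benzyloxy)-4,5-dimethoxyphenyl]-4-(iodomethyl)-2-oxotetrahydrofuran-3-carboxylate, CH2I trans to aryl, C3a epimerisable | COc1cc([C@H]2OC(=O)[C@@H](C(=O)OC)[C@@H]2CI)cc(OCc2ccccc2)c1OC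
F8 | step 8 | 4-[(S)-[3-(benzyloxy)-4,5-dimethoxyphenyl](hydroxy)methyl]-2-(3,4,5-trimethoxyphenyl)tetrahydrofuran-3,3-dicarboxylic acid | COc1cc([C@@H](O)[C@H]2CO[C@H](c3cc(OC)c(OC)c(OC)c3)C2(C(=O)O)C(=O)O)cc(OCc2ccccc2)c1OC
F9 | step 8 | carboxylic acid corresponding to ester 15 | COc1cc([C@H]2OC(=O)[C@@]3(C(=O)O)[C@@H]2CO[C@@H]3c2cc(OC)c(OC)c(OC)c2)cc(OCc2ccccc2)c1OC
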